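## Retrosynthetic overview

- Locants: the unprimed half is the 6-hydroxychromone (benzene ring A, pyranone ring B). The primed half is the 8-hydroxychromone (benzene ring C, pyranone ring D). The target comes from its 6,8'-di-O-methyl ether, with BBr3 as the last step.
- Key disconnection: C4'–C4a' of ring D, leading back to a 3-aryloxy-5-phenylpent-2-enoic acid hung on O1'. The plan rests on one feature. C8a', which bears O1', has two ortho neighbours: C8' is already oxygenated and C4a' is a C–H next to the C5–C5' axis. An acyl chain tethered through O1' therefore has only one carbon to acylate.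
- O1'–C2' comes from oxa-Michael addition of the biaryl phenol to tert-butyl 5-phenylpent-2-ynoate. A tert-butyl ester is used because acidolysis spares ring B, whereas hydroxide would attack it at C2.
- C5–C5' comes from Suzuki–Miyaura coupling of 5-bromo-6-methoxy-2-(2-phenylethyl)chromone with 3-hydroxy-4-methoxyphenylboronic acid. This is done while ring C still has no substituent beside the axis.
- Ring order: ring B is built on ring A (Baker–Venkataraman rearrangement, cyclodehydration, C5 bromination), ring C is then attached, and ring D is closed last.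

Key step: step 10

Assumption: the target SMILES defines no axial configuration, so the C5–C5' axis is formed without control and the product is taken as the racemate.

## Route

Step 1
Reactants: 1 2',5'-dihydroxyacetophenone; 2 3-phenylpropanoyl chloride
Product: 3 2-acetylbenzene-1,4-diyl bis(3-phenylpropanoate)
Conditions: 2 (2.3 equiv), pyridine, CH2Cl2, 0 °C → rt
Reagents that add atoms: none
Why: Pyridine-mediated O-acylation of both phenols should place on the hydrogen-bonded 2'-OH the acyl group needed for the rearrangement and mask the 5'-OH at the same time.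

Step 2
Reactants: 3 2-acetylbenzene-1,4-diyl bis(3-phenylpropanoate)
Product: 4 4-hydroxy-3-(3-oxo-5-phenylpentanoyl)phenyl 3-phenylpropanoate
Conditions: KOtBu (2.5 equiv), THF, 0 °C → rt; then aq. HCl
Reagents that add atoms: none
Why: In this Baker–Venkataraman rearrangement the methyl ketone, the most acidic C–H site, is enolised and attacks the adjacent ortho ester through a six-membered transition state, the diketonate acts as a thermodynamic sink, and any material that loses the remote ester converges on 5 in step 3.

Step 3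
Reactants: 4 4-hydroxy-3-(3-oxo-5-phenylpentanoyl)phenyl 3-phenylpropanoate
Product: 5 6-hydroxy-2-(2-phenylethyl)-4H-chromen-4-one
Conditions: conc. HCl, MeOH, reflux
Reagents that add atoms: none
Why: Acid-catalysed cyclodehydration of the o-hydroxyaryl 1,3-diketone (hemiketal formation, loss of water) closes ring B, and the same medium removes the aryl ester by acid-catalysed transesterification with methanol.

Step 4
Reactants: 5 6-hydroxy-2-(2-phenylethyl)-4H-chromen-4-one
Product: 6 5-bromo-6-hydroxy-2-(2-phenylethyl)-4H-chromen-4-one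
Conditions: NBS (1.0 equiv), DMF, 0 °C, dark
Reagents that add atoms: N-bromosuccinimide, O=C1CCC(=O)N1Br
Why: In this electrophilic aromatic bromination ortho to the free phenol, the O1–C8a=C4a–C4=O conjugation makes C5=C6 the enol-like bond, as in 2-naphthol, so C5 should be attacked rather than C7, and the phenol ring should outrun C3 and the side-chain phenyl ring.

Step 5
Reactants: 6 5-bromo-6-hydroxy-2-(2-phenylethyl)-4H-chromen-4-one
Product: 7 5-bromo-6-methoxy-2-(2-phenylethyl)-4H-chromen-4-one
Conditions: MeI, K2CO3, acetone, reflux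
Reagents that add atoms: iodomethane, CI
Why: Williamson ether synthesis on the only acidic O–H should be clean, since anhydrous carbonate does not harm the chromone.

Step 6
Reactants: 7 5-bromo-6-methoxy-2-(2-phenylethyl)-4H-chromen-4-one; 8 3-hydroxy-4-methoxyphenylboronic acid
Product: 9 5-(3-hydroxy-4-methoxyphenyl)-6-methoxy-2-(2-phenylethyl)-4H-chromen-4-one
Conditions: Pd(OAc)2 (3 mol %), SPhos (6 mol %), K3PO4 (3 equiv), toluene–H2O, 90 °C; acidic work-up
Reagents that add atoms: none
Why: In this Suzuki–Miyaura coupling the bulky electron-rich biarylphosphine lets zerovalent palladium insert into the doubly ortho-flanked C5–Br bond, the boronic acid has both ortho positions free, and the phenol is tolerated as its phenoxide.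

Step 7
Reactants: 10 4-phenyl-1-butyne
Product: 12 tert-butyl 5-phenylpent-2-ynoate, via lithium 4-phenylbut-1-yn-1-ide 11 (not isolated)
Conditions: n-BuLi, THF, −78 °C; Boc2O, −78 °C → 0 °C; aq. NH4Cl
Reagents that add atoms: di-tert-butyl dicarbonate, CC(C)(C)OC(=O)OC(=O)OC(C)(C)C; n-butyllithium, [Li]CCCC (supplies the lithium of 11 only)
Why: Deprotonation of the terminal alkyne and alkoxycarbonylation of the lithium acetylide with the dicarbonate is a standard route to tert-butyl alkynoates.

Step 8
Reactants: 9 5-(3-hydroxy-4-methoxyphenyl)-6-methoxy-2-(2-phenylethyl)-4H-chromen-4-one; 12 tert-butyl 5-phenylpent-2-ynoate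
Product: 13 tert-butyl (E)-3-{2-methoxy-5-[6-methoxy-4-oxo-2-(2-phenylethyl)-4H-chromen-5-yl]phenoxy}-5-phenylpent-2-enoate
Conditions: 12 (1.5 equiv), Cs2CO3 (0.3 equiv), DMF, 50 °C
Reagents that add atoms: none
Why: In this base-catalysed oxa-Michael addition the phenoxide attacks the β-carbon of the ynoate, the phenol serves as proton source so only a catalytic weak base is needed, reversible addition should favour the E enol ether, and any Z isomer is carried along because both geometries converge in step 10.

Step 9
Reactants: 13 tert-butyl (E)-3-{2-methoxy-5-[6-methoxy-4-oxo-2-(2-phenylethyl)-4H-chromen-5-yl]phenoxy}-5-phenylpent-2-enoate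
Product: 14 (E)-3-{2-methoxy-5-[6-methoxy-4-oxo-2-(2-phenylethyl)-4H-chromen-5-yl]phenoxy}-5-phenylpent-2-enoic acid
Conditions: CF3CO2H–CH2Cl2 (1:3), anhydrous, 0 °C → rt
Reagents that add atoms: none
Why: Acidolysis of the tert-butyl ester by loss of the tert-butyl cation as isobutene needs no hydroxide, so ring B, the methyl ethers and, in the absence of water, the electron-poor enol ether should survive.

Step 10
Reactants: 14 (E)-3-{2-methoxy-5-[6-methoxy-4-oxo-2-(2-phenylethyl)-4H-chromen-5-yl]phenoxy}-5-phenylpent-2-enoic acid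
Product: 16 6,8'-dimethoxy-2,2'-bis(2-phenylethyl)-4H,4'H-[5,5'-bichromene]-4,4'-dione, via (Z)-enoic acid 15 (not isolated)
Conditions: P2O5–CH3SO3H (1:10 w/w), rt → 50 °C; ice–water
Reagents that add atoms: none
Why: The medium converts the carboxyl group into a mixed anhydride or acylium ion, and protonation of this push–pull enol ether lowers the C2=C3 bond order so that 14 equilibrates with 15, the only geometry in which the acyl carbon can reach ring C. C4a' then attacks the acyl carbon in an intramolecular electrophilic aromatic substitution, and loss of the proton restores the arene, forming C4'–C4a' and the pyranone. The closest known reaction type is the acid-mediated cyclisation of β-aryloxyacrylic and β-aryloxycrotonic acids to chromones, an intramolecular Friedel–Crafts acylation. Ring D closes in a six-membered mode that is exo at the acyl carbon (6-exo-trig for the mixed anhydride, 6-exo-dig for a free acylium ion); no stereocentre is created and the C5–C5' axis is formed racemic. Regioselectivity is needed and is secured by the tether, because of the two carbons ortho to O1' only C4a' bears hydrogen (C8' carries OCH3), and C6' and C7' are out of reach. Chemoselectivity against seven-membered closure of the E isomer onto the side-chain phenyl ring rests on the faster six-membered closure at an oxygen-activated carbon, while rings A and B are switched off as the protonated chromone.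

Step 11
Reactants: 16 6,8'-dimethoxy-2,2'-bis(2-phenylethyl)-4H,4'H-[5,5'-bichromene]-4,4'-dione
Product: 17 6,8'-dihydroxy-2,2'-bis(2-phenylethyl)-4H,4'H-[5,5'-bichromene]-4,4'-dione (target)
Conditions: BBr3 (8 equiv), CH2Cl2, −78 °C → rt; then H2O
Reagents that add atoms: none
Why: Lewis-acid cleavage of aryl methyl ethers (boron coordination, bromide attack on methyl, hydrolysis of the aryl borates) should free both phenols, the excess reagent covering the two chromone carbonyls, which only complex reversibly.

## Compound list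

1 | 2',5'-dihydroxyacetophenone | CC(=O)c1cc(O)ccc1O | starting material
2 | 3-phenylpropanoyl chloride | O=C(Cl)CCc1ccccc1 | starting material
3 | 2-acetylbenzene-1,4-diyl bis(3-phenylpropanoate) | CC(=O)c1cc(OC(=O)CCc2ccccc2)ccc1OC(=O)CCc1ccccc1 | intermediate
4 | 4-hydroxy-3-(3-oxo-5-phenylpentanoyl)phenyl 3-phenylpropanoate (drawn as the diketo tautomer) | O=C(CCc1ccccc1)CC(=O)c1cc(OC(=O)CCc2ccccc2)ccc1O | intermediate
5 | 6-hydroxy-2-(2-phenylethyl)-4H-chromen-4-one | O=c1cc(CCc2ccccc2)oc2ccc(O)cc12 | intermediate
6 | 5-bromo-6-hydroxy-2-(2-phenylethyl)-4H-chromen-4-one | O=c1cc(CCc2ccccc2)oc2ccc(O)c(Br)c12 | intermediate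
7 | 5-bromo-6-methoxy-2-(2-phenylethyl)-4H-chromen-4-one | O=c1cc(CCc2ccccc2)oc2ccc(OC)c(Br)c12 | intermediate
8 | 3-hydroxy-4-methoxyphenylboronic acid | COc1ccc(B(O)O)cc1O | starting material
9 | 5-(3-hydroxy-4-methoxyphenyl)-6-methoxy-2-(2-phenylethyl)-4H-chromen-4-one | COc1ccc(-c2c(OC)ccc3oc(CCc4ccccc4)cc(=O)c23)cc1O | intermediate
10 | 4-phenyl-1-butyne | C#CCCc1ccccc1 | starting material
11 | lithium 4-phenylbut-1-yn-1-ide (not isolated) | [Li]C#CCCc1ccccc1 | intermediate
12 | tert-butyl 5-phenylpent-2-ynoate | CC(C)(C)OC(=O)C#CCCc1ccccc1 | intermediate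
13 | tert-butyl (E)-3-{2-methoxy-5-[6-methoxy-4-oxo-2-(2-phenylethyl)-4H-chromen-5-yl]phenoxy}-5-phenylpent-2-enoate | CC(C)(C)OC(=O)/C=C(\CCc1ccccc1)Oc1cc(-c2c(OC)ccc3oc(CCc4ccccc4)cc(=O)c23)ccc1OC | intermediate
14 | (E)-3-{2-methoxy-5-[6-methoxy-4-oxo-2-(2-phenylethyl)-4H-chromen-5-yl]phenoxy}-5-phenylpent-2-enoic acid | OC(=O)/C=C(\CCc1ccccc1)Oc1cc(-c2c(OC)ccc3oc(CCc4ccccc4)cc(=O)c23)ccc1OC | intermediate
15 | (Z)-3-{2-methoxy-5-[6-methoxy-4-oxo-2-(2-phenylethyl)-4H-chromen-5-yl]phenoxy}-5-phenylpent-2-enoic acid (reactive geometry, not isolated) | OC(=O)/C=C(/CCc1ccccc1)Oc1cc(-c2c(OC)ccc3oc(CCc4ccccc4)cc(=O)c23)ccc1OC | intermediate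
16 | 6,8'-dimethoxy-2,2'-bis(2-phenylethyl)-4H,4'H-[5,5'-bichromene]-4,4'-dione | COc1ccc2oc(CCc3ccccc3)cc(=O)c2c1-c1ccc(OC)c2oc(CCc3ccccc3)cc(=O)c12 | intermediate
17 | 6,8'-dihydroxy-2,2'-bis(2-phenylethyl)-4H,4'H-[5,5'-bichromene]-4,4'-dione | O=c1cc(CCc2ccccc2)oc2ccc(O)c(-c3ccc(O)c4oc(CCc5ccccc5)cc(=O)c34)c12 | target

## Step count

Total step count: 11.
Longest linear sequence: 10 steps (steps 1–6 and 8–11). Step 7 is a one-step branch.

## Steps most likely to fail

**Step 10.**
- What may go wrong: closure at C4a' may be slow. The carbon is wedged between O1' and the axis, it is meta to the methoxy group, and it sits beside a chromone that is fully protonated in the medium. Decarboxylation of the acid, seven-membered acylation of the side-chain phenyl ring from the E geometry, or methanesulfonylation of ring C could then take over.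
- Fallback: it sets out from 12, uses 7, and returns at 16. Ring D is closed before the axis exists.
- Commercial 5-bromo-2-methoxyphenol F1 is added to 12 (Cs2CO3 cat., DMF). This gives tert-butyl (E)-3-(5-bromo-2-methoxyphenoxy)-5-phenylpent-2-enoate F2.
- CF3CO2H then gives (E)-3-(5-bromo-2-methoxyphenoxy)-5-phenylpent-2-enoic acid F3.
- P2O5–CH3SO3H closes 5-bromo-8-methoxy-2-(2-phenylethyl)-4H-chromen-4-one F4, now beside a bromine atom rather than a cationic chromonyl group.
- Miyaura borylation (B2pin2, PdCl2(dppf), KOAc, dioxane, 90 °C) gives 8-methoxy-2-(2-phenylethyl)-5-(4,4,5,5-tetramethyl-1,3,2-dioxaborolan-2-yl)-4H-chromen-4-one F5.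
- Suzuki–Miyaura coupling of this boronate with 7 (Pd(OAc)2, SPhos, K3PO4, toluene–H2O, 100 °C) gives 16. The crowding is then carried by a tri-ortho-substituted cross-coupling, a known task for this ligand class.

**Step 8.**
- What may go wrong: addition of the ortho-methoxylated phenoxide to a β-alkyl ynoate may be sluggish. Base-induced migration of the triple bond through the allenoate to the phenyl-conjugated 2,4-dienoate could then consume the acceptor.
- Fallback: it sets out from 12, uses 9, and returns at 15. The conjugate addition is replaced by a vinyl C–O cross-coupling.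
- Anti hydroiodination of 12 (NaI, AcOH, 80 °C) gives tert-butyl (Z)-3-iodo-5-phenylpent-2-enoate F6.
- Ullmann-type coupling with 9 (CuI, N,N-dimethylglycine, Cs2CO3, dioxane, 70 °C) should proceed with retention. It gives tert-butyl (Z)-3-{2-methoxy-5-[6-methoxy-4-oxo-2-(2-phenylethyl)-4H-chromen-5-yl]phenoxy}-5-phenylpent-2-enoate F7.
- CF3CO2H–CH2Cl2 then delivers 15 directly in the reactive geometry for step 10.

**Step 4.**
- What may go wrong: site selectivity may be poor. Attack at C7 or C3, or double bromination, could compete with attack at the peri-hindered C5.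
- Fallback: it sets out from 2 and returns at 7, bypassing 3–6. The bromine is placed by directed metalation before ring B is built.
- Commercial 2-bromo-1,4-dimethoxybenzene F8 is lithiated at the C–H flanked by Br and OCH3 (LiN(i-Pr)2, THF, −78 °C). Trapping with N-methoxy-N-methylacetamide gives 1-(2-bromo-3,6-dimethoxyphenyl)ethan-1-one F9.
- Chelation-controlled cleavage of the methoxy group ortho to the carbonyl (BCl3, CH2Cl2, −78 → 0 °C) gives 1-(2-bromo-6-hydroxy-3-methoxyphenyl)ethan-1-one F10.
- Acylation with 2 (pyridine, CH2Cl2) gives 2-acetyl-3-bromo-4-methoxyphenyl 3-phenylpropanoate F11.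
- Baker–Venkataraman rearrangement (KOtBu, THF) gives 1-(2-bromo-6-hydroxy-3-methoxyphenyl)-5-phenylpentane-1,3-dione F12.
- Treatment with HCl in refluxing MeOH closes ring B to give 7.

## Further compounds

F1 | step 10 | 5-bromo-2-methoxyphenol (purchased) | COc1ccc(Br)cc1O
F2 | step 10 | tert-butyl (E)-3-(5-bromo-2-methoxyphenoxy)-5-phenylpent-2-enoate | CC(C)(C)OC(=O)/C=C(\CCc1ccccc1)Oc1cc(Br)ccc1OC
F3 | step 10 | (E)-3-(5-bromo-2-methoxyphenoxy)-5-phenylpent-2-enoic acid | OC(=O)/C=C(\CCc1ccccc1)Oc1cc(Br)ccc1OC
F4 | step 10 | 5-bromo-8-methoxy-2-(2-phenylethyl)-4H-chromen-4-one | COc1ccc(Br)c2c(=O)cc(CCc3ccccc3)oc12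
F5 | step 10 | 8-methoxy-2-(2-phenylethyl)-5-(4,4,5,5-tetramethyl-1,3,2-dioxaborolan-2-yl)-4H-chromen-4-one | COc1ccc(B2OC(C)(C)C(C)(C)O2)c2c(=O)cc(CCc3ccccc3)oc12
F6 | step 8 | tert-butyl (Z)-3-iodo-5-phenylpent-2-enoate | CC(C)(C)OC(=O)/C=C(\I)CCc1ccccc1
F7 | step 8 | tert-butyl (Z)-3-{2-methoxy-5-[6-methoxy-4-oxo-2-(2-phenylethyl)-4H-chromen-5-yl]phenoxy}-5-phenylpent-2-enoate | CC(C)(C)OC(=O)/C=C(/CCc1ccccc1)Oc1cc(-c2c(OC)ccc3oc(CCc4ccccc4)cc(=O)c23)ccc1OC
F8 | step 4 | 2-bromo-1,4-dimethoxybenzene (purchased) | COc1ccc(OC)c(Br)c1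
F9 | step 4 | 1-(2-bromo-3,6-dimethoxyphenyl)ethan-1-one | CC(=O)c1c(Br)c(OC)ccc1OC
F10 | step 4 | 1-(2-bromo-6-hydroxy-3-methoxyphenyl)ethan-1-one | CC(=O)c1c(Br)c(OC)ccc1O
F11 | step 4 | 2-acetyl-3-bromo-4-methoxyphenyl 3-phenylpropanoate | CC(=O)c1c(Br)c(OC)ccc1OC(=O)CCc1ccccc1
F12 | step 4 | 1-(2-bromo-6-hydroxy-3-methoxyphenyl)-5-phenylpentane-1,3-dione | O=C(CCc1ccccc1)CC(=O)c1c(Br)c(OC)ccc1O
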